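The stirred flask asked about was the green run itself, followed up to the moment of choice, so I needed one number to say what the next 80 min could bring.

- green: electrophile 0.80 M; nucleophile 0.80 M; gas 200 mM (held); the very flask that is asked about, followed so far
- flask: electrophile 0.80 M; nucleophile 0.800 M; gas 200 mM (held); time 4.0 h

green run (percent of the electrophile charged)

| time / h | target / % | electrophile / % |
|---|---|---|
| 0.250 | 8.5 | 91.6 |
| 0.833 | 20.9 | 75.9 |
| 1.33 | 25.2 | 65.6 |
| 2.00 | 29.0 | 56.4 |
| 3.00 | 30.8 | 47.2 |
| 4.00 | 31.1 | 39.0 |

(standard deviation of a reading: 0.5 percentage points)

- south-east: at 4.0 h add nucleophile, 50.0% of the amount charged, then wait 80 min
- south-west: at 4.0 h add electrophile, 50.0% of the amount charged, then wait 80 min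
- north: at 4.0 h take out 90% of the target then present, then wait 80 min
- south: change nothing and wait 80 min more

- for acid set free the crystals are counted in
- as a solid, counted per litre of solution: crystals
- at the start none of free base is dissolved
- what is taken out of target is counted as made
- the earlier runs were read with a standard deviation of 0.5 percentage points
- steps thought possible: nucleophile + acid set free <-> protonated nucleophile; gas <-> free base; crystals <-> acid set free; acid set free + free base <-> salt of the base; target <-> isomer of the product; electrophile + nucleophile -> acid set free + target
- additions bring no volume worth counting

1. target, in percent of the electrophile first charged, at 4.0 h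
2. which option adds most target ("none" when 2 percentage points or less is all one gets) (south-east / south-west / north / south / none)
3. target present, with what was taken out counted in, in percent of the electrophile first charged, after north
4. target present, with what was taken out counted in, in percent of the electrophile first charged, after south

At the last reading 39.0% of the electrophile was left and 31.1% stood as target, so the share of reacted electrophile standing as target (the cumulative selectivity) was 0.510. With equal charges I took the reciprocal of the fraction left to climb in a straight line, at 0.391 h⁻¹, which left 32.4% after the wait and 6.6 percentage points newly reacted. Freezing the share, I reckoned that waiting in the south option earned 3.4 points. Either addition lifted the opening rate 2.28 times and so earned about 7.7 points. North banked 28.0%, and if the reacted material still in the flask returned to the same share, it gained 17 points, more than an addition. I therefore chose north, with totals of 48.2% after north and 34.5% after south.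

The forecast also chose north, with 31.1% now, but its 41.8% after north and 31.5% after south lay below my totals; of waiting it held that “target stays near its moving steady state”.

The flask gave 31.9% now, and north won with 12 points, against 5.9 points for south-east, 5.8 points for south-west and 0.74 points for south, ending at 43.8% after north and 32.6% after south, both below my totals.

    nucleophile + acid set free ⇌ protonated nucleophile, settled at all times (K = 263 L mol⁻¹)
    gas ⇌ free base, rate k2*(csat - [free base]) (kL = 0.0291 min⁻¹)
    crystals ⇌ acid set free, rate k3*(cs3 - [acid set free]) while solid is left; crystals form when [acid set free] > cs3 (solubility = 37.0 mM, k = 2.28 min⁻¹)
    acid set free + free base ⇌ salt of the base, settled at all times (K = 27000 L mol⁻¹)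
    target ⇌ isomer of the product (K = 1.38, k = 0.00804 min⁻¹)
    electrophile + nucleophile → acid set free + target (k = 0.00826 L mol⁻¹ min⁻¹)

The relaxation half-life of target and isomer was 0.833 h, shorter than the 4.0 h of the run, and at that time the flask held a share of 0.525 as target. In the neighbour charged with 0.32 M of electrophile, 27.7% was left, so my share gave 36.9% of target, and the computed amount was 38.4%.

Readings and results come from a simulation for an exercise; noise was put on by code.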